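**Plan** (side chain numbered C1 to C19 outward from the pyrrole ring; ring numbered as in the target, CHO on C2, chain on C5)
Cuts: ring C2–CHO and the N–H mask first. Then C11–C12 together with C9–C10, which lifts C10=C11 out as acetylene. Then ring C5–C1, and inside the C12–C19 piece, C14–C15.
Enabling feature: C10 and C11 are two unsubstituted cis-olefinic CH atoms. They lie between the saturated C1–C9 tether to the pyrrole ring and the doubly allylic C12H2, so C10=C11 maps onto acetylene, and a C9 organocopper and a C8 primary allylic bromide can be joined to it in one flask.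
Forward: the purchased pyrrole ring is N-SEM protected, lithiated next to nitrogen and alkylated (fragment 1, ring plus C1–C9). Pent-2-ynyl bromide and propargyl alcohol give the C12–C19 dienyl bromide (fragment 2). The cuprate of fragment 1, acetylene and fragment 2 then give the full C19 triene; SEM is removed and the ring is formylated last.
Geometry: there are no stereocentres. C10=C11 is Z from syn-carbocupration with retention in the coupling; C13=C14 and C16=C17 are Z from syn semihydrogenation of a skipped diyne.

Key step: step 7

Assumption: both alkenyl ligands of cuprate 16 are taken to transfer to the reactive allylic bromide, so step 7 is balanced with half an equivalent of CuBr·SMe2 per iodide 7.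

Step 1
Reactants: 1 pyrrole
Product: 3 1-{[2-(trimethylsilyl)ethoxy]methyl}-1H-pyrrole (N-SEM-pyrrole), via sodium pyrrolide 2 (not isolated)
Conditions: NaH, DMF, 0 °C; SEMCl, 0 °C → rt
Reagents that add atoms: 2-(trimethylsilyl)ethoxymethyl chloride (SEMCl), C[Si](C)(C)CCOCCl
Why: N-alkylation of the sodium pyrrolide by the reactive chloromethyl ether should occur at nitrogen (N-protection), and the SEM group later serves both as director for lithiation and as mask for the acidic N–H in the organometallic key step.

Step 2
Reactants: 3 N-SEM-pyrrole; 4 1,9-dibromononane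
Product: 6 2-(9-bromononyl)-1-{[2-(trimethylsilyl)ethoxy]methyl}-1H-pyrrole, via 2-lithio-N-SEM-pyrrole 5 (not isolated)
Conditions: n-BuLi, THF, −10 → 0 °C; 4 (3 equiv), DMPU, 0 °C → rt
Reagents that add atoms: none
Why: The SEM oxygen and the ring nitrogen direct n-BuLi to the alpha carbon (directed alpha-lithiation of an N-protected pyrrole), and 5 should displace one bromide of the symmetrical dibromide in an SN2 alkylation, the excess of 4 keeping double substitution down.

Step 3
Reactants: 6 2-(9-bromononyl)-N-SEM-pyrrole
Product: 7 2-(9-iodononyl)-1-{[2-(trimethylsilyl)ethoxy]methyl}-1H-pyrrole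
Conditions: NaI, acetone, reflux
Reagents that add atoms: sodium iodide, [Na+].[I-]
Why: The Finkelstein reaction, driven by precipitation of NaBr from acetone, should give the primary iodide needed for a clean lithium–iodine exchange, and the SEM group and the pyrrole ring are inert to it.

Step 4
Reactants: 8 1-bromopent-2-yne; 9 prop-2-yn-1-ol
Product: 10 octa-2,5-diyn-1-ol
Conditions: CuI, NaI, Cs2CO3, DMF, rt
Reagents that add atoms: none
Why: The copper-mediated sp–sp3 coupling of a terminal alkyne and a propargylic bromide under mild carbonate base is the standard entry to skipped diynes, tolerates the free hydroxyl group and avoids base-induced isomerisation to allenes.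

Step 5
Reactants: 10 octa-2,5-diyn-1-ol
Product: 11 (2Z,5Z)-octa-2,5-dien-1-ol
Conditions: H2 (1 atm), Ni(OAc)2·4H2O, NaBH4, H2NCH2CH2NH2, EtOH, rt
Reagents that add atoms: none
Why: Syn semihydrogenation over the amine-poisoned nickel boride catalyst delivers both hydrogens to one face of each alkyne and should stop at the alkene stage, which sets the two Z alkenes that become C13=C14 and C16=C17.

Step 6
Reactants: 11 (2Z,5Z)-octa-2,5-dien-1-ol
Product: 12 (2Z,5Z)-1-bromoocta-2,5-diene
Conditions: CBr4, PPh3, CH2Cl2, −20 → 0 °C; used at once
Reagents that add atoms: carbon tetrabromide, BrC(Br)(Br)Br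
Why: In the Appel reaction bromide displaces the primary alkoxyphosphonium ion by SN2 under essentially neutral conditions, so no allylic transposition or Z to E isomerisation is expected.

Step 7
Reactants: 7 2-(9-iodononyl)-N-SEM-pyrrole; 13 acetylene; 12 (2Z,5Z)-1-bromoocta-2,5-diene
Product: 17 2-[(10Z,13Z,16Z)-nonadeca-10,13,16-trien-1-yl]-1-{[2-(trimethylsilyl)ethoxy]methyl}-1H-pyrrole, via alkyllithium 14 (not isolated), via lithium dialkylcuprate 15 (not isolated), via lithium Z-dialkenylcuprate 16 (not isolated)
Conditions: 7, t-BuLi (2.0 equiv), Et2O/pentane, −78 °C; CuBr·SMe2 (0.5 equiv), −78 → −35 °C; 13 (1.0 equiv), −50 → −25 °C; 12 (1.0 equiv), THF, −40 → 0 °C; aq NH4Cl/NH3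
Reagents that add atoms: none
Why: Lithium–iodine exchange converts 7 into the primary alkyllithium 14 and CuBr·SMe2 gathers two of these into the Gilman-type homocuprate 15, each C(sp3)–Cu bond of which adds syn across one molecule of acetylene through a four-centre transition state, so that in 16 the C1–C9 chain and the copper atom stand cis on C10=C11. Cuprate 16 then attacks the primary allylic bromide 12 by oxidative addition to a trivalent allylcopper species and rapid reductive elimination, which forms C11–C12 with retention at the alkenyl carbon. The closest known reaction type is the carbocupration of acetylene by lithium dialkylcuprates followed by allylation of the Z-alkenylcuprate, an established one-flask entry to Z-configured 1,4-dienes. No ring is closed and no stereocentre is made; the one new stereoelement, the Z alkene C10=C11, is controlled by the syn addition and by the configurational stability of alkenylcopper species at low temperature. The step needs a single insertion of acetylene, secured by one equivalent of gas per alkyl group and by staying below −20 °C where an alkenylcuprate does not add to a further acetylene, and it needs coupling at the alpha carbon of 12 with the allyl Z geometry intact, secured by the unhindered CH2Br terminus set against the substituted gamma carbon (C14), by the preference of homocuprates for the less substituted allyl terminus and by the low temperature. The SEM group takes away the acidic N–H and the formyl group is not yet present, so the pyrrole ring offers nothing that quenches 14, 15 or 16, and its free alpha C–H is not metalated under these conditions.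

Step 8
Reactants: 17 N-SEM trienylpyrrole
Product: 18 2-[(10Z,13Z,16Z)-nonadeca-10,13,16-trien-1-yl]-1H-pyrrole
Conditions: Bu4NF (1 M in THF), THF, reflux
Reagents that add atoms: none
Why: Fluoride attack on silicon triggers the beta-elimination typical of SEM cleavage (loss of ethylene, then of formaldehyde from the N-hydroxymethyl stage), a deprotection known for 2-alkylpyrroles, and the non-conjugated triene is not acidic enough to be isomerised by fluoride.

Step 9
Reactants: 18 2-trienyl-1H-pyrrole
Product: 20 mycalazal 20 5-[(10Z,13Z,16Z)-nonadeca-10,13,16-trien-1-yl]-1H-pyrrole-2-carbaldehyde, via iminium chloride 19 (not isolated)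
Conditions: POCl3, DMF, CH2Cl2, 0 °C → rt; aq NaOH, 0 °C → rt
Reagents that add atoms: N,N-dimethylformamide, CN(C)C=O; water, O
Why: In the Vilsmeier–Haack formylation the chloroiminium ion should attack the only free alpha position of the 2-alkylpyrrole, its most nucleophilic carbon, while the isolated Z alkenes are inert to this weak electrophile, and basic hydrolysis of 19 gives the aldehyde.

**Compound list**
1 | pyrrole | c1cc[nH]c1 | starting material
2 | sodium pyrrolide | [Na+].c1cc[n-]c1 | intermediate
3 | 1-{[2-(trimethylsilyl)ethoxy]methyl}-1H-pyrrole | C[Si](C)(C)CCOCn1cccc1 | intermediate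
4 | 1,9-dibromononane | BrCCCCCCCCCBr | starting material
5 | 2-lithio-1-{[2-(trimethylsilyl)ethoxy]methyl}-1H-pyrrole | [Li]c1cccn1COCC[Si](C)(C)C | intermediate
6 | 2-(9-bromononyl)-1-{[2-(trimethylsilyl)ethoxy]methyl}-1H-pyrrole | BrCCCCCCCCCc1cccn1COCC[Si](C)(C)C | intermediate
7 | 2-(9-iodononyl)-1-{[2-(trimethylsilyl)ethoxy]methyl}-1H-pyrrole | ICCCCCCCCCc1cccn1COCC[Si](C)(C)C | intermediate
8 | 1-bromopent-2-yne | CCC#CCBr | starting material
9 | prop-2-yn-1-ol | C#CCO | starting material
10 | octa-2,5-diyn-1-ol | CCC#CCC#CCO | intermediate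
11 | (2Z,5Z)-octa-2,5-dien-1-ol | CC/C=C\C/C=C\CO | intermediate
12 | (2Z,5Z)-1-bromoocta-2,5-diene | CC/C=C\C/C=C\CBr | intermediate
13 | acetylene | C#C | starting material
14 | 9-(1-SEM-pyrrol-2-yl)nonyllithium | [Li]CCCCCCCCCc1cccn1COCC[Si](C)(C)C | intermediate
15 | lithium bis[9-(1-SEM-pyrrol-2-yl)nonyl]cuprate | [Li+].C[Si](C)(C)CCOCn1cccc1CCCCCCCCC[Cu-]CCCCCCCCCc1cccn1COCC[Si](C)(C)C | intermediate
16 | lithium bis[(1Z)-11-(1-SEM-pyrrol-2-yl)undec-1-en-1-yl]cuprate | [Li+].C[Si](C)(C)CCOCn1cccc1CCCCCCCCC/C=C\[Cu-]/C=C\CCCCCCCCCc1cccn1COCC[Si](C)(C)C | intermediate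
17 | 2-[(10Z,13Z,16Z)-nonadeca-10,13,16-trien-1-yl]-1-{[2-(trimethylsilyl)ethoxy]methyl}-1H-pyrrole | CC/C=C\C/C=C\C/C=C\CCCCCCCCCc1cccn1COCC[Si](C)(C)C | intermediate
18 | 2-[(10Z,13Z,16Z)-nonadeca-10,13,16-trien-1-yl]-1H-pyrrole | CC/C=C\C/C=C\C/C=C\CCCCCCCCCc1ccc[nH]1 | intermediate
19 | dimethyl({5-[(10Z,13Z,16Z)-nonadeca-10,13,16-trien-1-yl]-1H-pyrrol-2-yl}methylidene)ammonium chloride | CC/C=C\C/C=C\C/C=C\CCCCCCCCCc1ccc(C=[N+](C)C)[nH]1.[Cl-] | intermediate
20 | mycalazal 20, 5-[(10Z,13Z,16Z)-nonadeca-10,13,16-trien-1-yl]-1H-pyrrole-2-carbaldehyde | CC/C=C\C/C=C\C/C=C\CCCCCCCCCc1ccc(C=O)[nH]1 | target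

Total step count: 9. Longest linear sequence: 6 (steps 1, 2, 3, 7, 8, 9); steps 4 to 6 build fragment 2 in parallel.

**Steps most likely to fail**

1. Step 7.
 - What may go wrong: attack of the alkenylcuprate at the gamma carbon of the allylic bromide (allylic transposition); partial Z to E erosion of the allyl unit through a trivalent pi-allylcopper species; a second insertion of acetylene; transfer of only one of the two alkenyl ligands; or premature protonation of the organometallics.
 - Fallback: the same bond is made at the alkyne oxidation level. It sets out from 7 and 10 and comes back at 17.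
 - Displacement of the iodide of 7 by lithium acetylide–ethylenediamine complex in DMSO gives 2-(undec-10-yn-1-yl)-1-SEM-pyrrole F1.
 - Appel bromination of 10 (CBr4, PPh3) gives 1-bromoocta-2,5-diyne F2.
 - CuI/NaI/Cs2CO3 coupling of F1 and F2 in DMF gives the skipped triyne 2-(nonadeca-10,13,16-triyn-1-yl)-1-SEM-pyrrole F3.
 - Threefold syn semihydrogenation of F3 over the catalyst from Ni(OAc)2·4H2O, NaBH4 and ethylenediamine gives 17.

2. Step 8.
 - What may go wrong: sluggish fluoride-induced fragmentation, because the electron-rich 2-alkylpyrrolide is a poor leaving group; stalling before formaldehyde is lost; and recapture of formaldehyde by the nucleophilic ring.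
 - Fallback: the last two operations are inverted so that the departing pyrrolide is stabilised by the formyl group. It sets out from 17 and comes back at 20, bypassing 18 and 19.
 - Vilsmeier–Haack formylation of 17 at its free alpha position passes through the N-SEM iminium chloride F4 and, after basic hydrolysis, gives 5-[(10Z,13Z,16Z)-nonadeca-10,13,16-trien-1-yl]-1-SEM-pyrrole-2-carbaldehyde F5.
 - Bu4NF in THF then releases 20.

3. Step 2.
 - What may go wrong: incomplete alkylation of the lithiopyrrole by an unactivated primary bromide, competing elimination, and double substitution of the dibromide.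
 - Fallback: the ring–chain bond is made by C-acylation and deoxygenation instead of carbanion alkylation. It sets out from 1 and comes back at 6.
 - Commercial 9-bromononanoic acid and (COCl)2 give 9-bromononanoyl chloride F6.
 - Compound 1 and EtMgBr give pyrrol-1-ylmagnesium bromide F7, which is C-acylated by F6 (Oddo-type acylation) to 9-bromo-1-(1H-pyrrol-2-yl)nonan-1-one F8.
 - NaBH4 in refluxing 2-propanol, the known deoxygenation of 2-acylpyrroles through the azafulvene, gives 2-(9-bromononyl)-1H-pyrrole F9.
 - NaH at 0 °C gives sodium 2-(9-bromononyl)pyrrol-1-ide F10, which is trapped at once by SEMCl to give 6.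

**Further compounds**
F1 | step 7 | 2-(undec-10-yn-1-yl)-1-{[2-(trimethylsilyl)ethoxy]methyl}-1H-pyrrole | C#CCCCCCCCCCc1cccn1COCC[Si](C)(C)C
F2 | step 7 | 1-bromoocta-2,5-diyne | CCC#CCC#CCBr
F3 | step 7 | 2-(nonadeca-10,13,16-triyn-1-yl)-1-{[2-(trimethylsilyl)ethoxy]methyl}-1H-pyrrole | CCC#CCC#CCC#CCCCCCCCCCc1cccn1COCC[Si](C)(C)C
F4 | step 8 | dimethyl({5-[(10Z,13Z,16Z)-nonadeca-10,13,16-trien-1-yl]-1-SEM-pyrrol-2-yl}methylidene)ammonium chloride | CC/C=C\C/C=C\C/C=C\CCCCCCCCCc1ccc(C=[N+](C)C)n1COCC[Si](C)(C)C.[Cl-]
F5 | step 8 | 5-[(10Z,13Z,16Z)-nonadeca-10,13,16-trien-1-yl]-1-{[2-(trimethylsilyl)ethoxy]methyl}-1H-pyrrole-2-carbaldehyde | CC/C=C\C/C=C\C/C=C\CCCCCCCCCc1ccc(C=O)n1COCC[Si](C)(C)C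
F6 | step 2 | 9-bromononanoyl chloride | O=C(Cl)CCCCCCCCBr
F7 | step 2 | pyrrol-1-ylmagnesium bromide | Br[Mg]n1cccc1
F8 | step 2 | 9-bromo-1-(1H-pyrrol-2-yl)nonan-1-one | O=C(CCCCCCCCBr)c1ccc[nH]1
F9 | step 2 | 2-(9-bromononyl)-1H-pyrrole | BrCCCCCCCCCc1ccc[nH]1
F10 | step 2 | sodium 2-(9-bromononyl)pyrrol-1-ide | [Na+].BrCCCCCCCCCc1ccc[n-]1
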